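| flask | left-handed substrate | right-handed substrate | partner | catalyst | added ligand | remark | time |
|---|---|---|---|---|---|---|---|
| red | 0.25 M | 0.25 M | 0.15 M | 6 mM | 68 mM | run made earlier |  |
| violet | 0.25 M | 0.25 M | 0.15 M | 9 mM | 68 mM | run made earlier |  |
| ochre | 0.25 M | 0.25 M | 0.15 M | 12 mM | 34 mM | run made earlier |  |
| flask | 0.25 M | 0.25 M | 0.150 M | 12 mM | 68 mM |  | 2.0 min |

- red (time / min: left-handed substrate / %, right-handed substrate / %): 0.417: 37.7, 43.3; 0.833: 36.3, 42.0; 1.33: 35.3, 42.3; 1.50: 34.9, 42.4; 2.00: 35.6, 43.7; 2.50: 34.9, 42.1
- violet (time / min: left-handed substrate / %, right-handed substrate / %): 0.200: 37.4, 43.5; 0.333: 35.0, 42.0; 0.500: 34.8, 42.2; 0.833: 34.1, 41.3; 1.33: 35.4, 41.4; 2.50: 34.0, 41.2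
- ochre (time / min: left-handed substrate / %, right-handed substrate / %): 0.200: 35.0, 42.1; 0.333: 34.6, 41.3; 0.667: 32.6, 41.0; 1.33: 33.1, 40.5; 2.50: 33.7, 40.6

(each reading ± 0.5 percentage points)

- catalyst is single-handed; left-handed substrate and right-handed substrate are mirror images of each other, charged as a racemate, each of them at the stated concentration
- an excess is below zero if the other one leads

- part of the left-handed substrate and right-handed substrate charged together that has reacted at 2.0 min
- excess of left-handed product over right-handed product in the product at 2.0 min
- excess of right-handed substrate over left-handed substrate among what is left of the two at 2.0 min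

Early on, the ochre run was nearly finished: by its readings it had 22.9% of the two substrates reacted at 0.200 min and 25.7% at 2.50 min. So I wrote the balance of the partner, which I took as the limiting reagent. Assuming one partner per substrate converted, the reacted part has a partner ceiling, the partner charged as a fraction of both substrates charged: 30.0%, the same in each run and in the flask.

Two amounts then mattered: that ceiling and the part reacted when the readings level off. Their ratio is the share of the partner that found a substrate. By their last readings the red run stood at 76.7% of its ceiling and the ochre run at 85.7%, a larger share, with more catalyst and less added ligand. I read the part of each ceiling not reached as partner lost some other way. The flask has ochre's catalyst but red's ligand, so I put it a little below 25.7% reacted.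

The forecast gave 25.6% reacted, with excesses of 29.5% in the product and 10.2% in the remaining substrate, judging that “the catalyst appears to die rather than the reaction reach equilibrium”.

The flask gave 25.8%, 29.0% and 10.1%, so the forecast held.

    partner + catalyst + left-handed substrate → catalyst + left-handed product (k = 46.0 M⁻² s⁻¹)
    partner + catalyst + right-handed substrate → catalyst + right-handed product (k = 23.0 M⁻² s⁻¹)
    2 partner → self-condensation product (k = 0.150 M⁻¹ s⁻¹)
    catalyst + added ligand ⇌ idle complex (K = 41.0 M⁻¹, k = 0.460 M⁻¹ s⁻¹)
    partner → decomposed reagent (k = 0.00500 s⁻¹)

The flask reached 86.0% of its ceiling, and it stopped through the running short of partner: at 2.00 min the partner stood at 0.015% of its charge, far less than the 67% of left-handed substrate. With that shortage taken away, the same flask gave 93.4% reacted at that time. The neighbour flask with 0.26 M of partner had a ceiling of 52.0% and reached 40.7%, which is 78.3% of it.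

The earlier runs and the new flask were computed for substances that don't exist; noise was put on by code.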